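**Retrosynthetic overview**
- Feature: pyrrole carbons C2–C5 lie between two oxygen-bearing carbons, the acyl carbon C1' on C2 and the hydroxymethyl carbon C6 on C5. Without N1, the string C1'–C2–C3–C4–C5–C6 is a 2,4-diyne-1,6-diol built from two propargylic alcohols.
- Target ⇒ desilylation and oxidation of the C1' carbinol ⇒ pyrrolyl carbinol ⇒ N1–C2 and N1–C5 (double hydroamination with NH3) ⇒ mono-silylated diynediol.
- Diynediol ⇒ C3–C4 (sp–sp Cadiot–Chodkiewicz union) ⇒ O-silylated 3-bromopropargyl alcohol + 18-methylnonadec-1-yn-3-ol.
- Alkynol ⇒ ethynylmagnesium bromide + 16-methylheptadecanal ⇒ C12 bromo alcohol + C6 bromide (copper-catalysed Grignard coupling).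
- Ring order: there is one ring, the pyrrole, and it closes in step 7 after the whole carbon chain is in place.

Key step: step 6

Remark on the chemistry: locants are N1, C2 (acyl-bearing), C3, C4, C5 (CH2OH-bearing), C1' (carbonyl carbon) and C6 (hydroxymethyl carbon). The target has no stereocentre, so the C1' carbinol centre made in step 3 is carried as the racemate and erased in step 8.

Step 1
Reactants: 1 1-bromo-4-methylpentane; 2 12-bromododecan-1-ol
Product: 4 16-methylheptadecan-1-ol, via 4-methylpentylmagnesium bromide 3 (not isolated)
Conditions: 1 (2.6 equiv), Mg, THF, reflux; then 2, Li2CuCl4 (5 mol %), THF, −10 °C to rt; aqueous work-up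
Reagents that add atoms: magnesium turnings, [Mg] (its atom stays in intermediate 3 only)
Why: This is a copper-catalysed sp3–sp3 Grignard cross-coupling (Kochi type) of a primary alkylmagnesium bromide with a primary alkyl bromide, in which the first equivalent of 3 only deprotonates the hydroxyl group and the resulting alkoxide is inert.

Step 2
Reactants: 4 16-methylheptadecan-1-ol
Product: 5 16-methylheptadecanal
Conditions: TEMPO (10 mol %), PhI(OAc)2 (1.1 equiv), CH2Cl2, rt
Reagents that add atoms: none
Why: The oxoammonium-mediated (TEMPO/PhI(OAc)2) oxidation of a primary alcohol stops at the aldehyde in water-free CH2Cl2, and the saturated chain has no other oxidisable site.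

Step 3
Reactants: 5 16-methylheptadecanal; 6 ethynylmagnesium bromide (0.5 M in THF)
Product: 7 18-methylnonadec-1-yn-3-ol (racemic)
Conditions: 6 (1.3 equiv), THF, 0 °C to rt; aqueous work-up
Reagents that add atoms: none
Why: Grignard 1,2-addition of an acetylide to an unhindered aldehyde is reliable, and the new carbinol centre (C1') forms without facial control as the racemate, which is acceptable because step 8 erases it.

Step 4
Reactants: 8 propargyl alcohol
Product: 9 tert-butyldimethyl(prop-2-yn-1-yloxy)silane
Conditions: TBSCl (1.1 equiv), imidazole (1.5 equiv), CH2Cl2, 0 °C to rt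
Reagents that add atoms: tert-butyldimethylsilyl chloride, CC(C)(C)[Si](C)(C)Cl
Why: Imidazole-promoted silylation of a primary alcohol masks the C6 oxygen, so the two carbinols of the later diyne stay distinguishable.

Step 5
Reactants: 9 tert-butyldimethyl(prop-2-yn-1-yloxy)silane
Product: 10 (3-bromoprop-2-yn-1-yloxy)(tert-butyl)dimethylsilane
Conditions: NBS (1.15 equiv), AgNO3 (10 mol %), acetone, rt, dark
Reagents that add atoms: N-bromosuccinimide, O=C1CCC(=O)N1Br
Why: Silver-catalysed electrophilic bromination of a terminal alkyne passes through a silver acetylide that NBS intercepts, turns the natively nucleophilic C4 into an electrophilic sp carbon, and leaves the silyl ether untouched.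

Step 6
Reactants: 7 18-methylnonadec-1-yn-3-ol (racemic); 10 (3-bromoprop-2-yn-1-yloxy)(tert-butyl)dimethylsilane
Product: 11 1-(tert-butyldimethylsilyloxy)-21-methyldocosa-2,4-diyn-6-ol (racemic)
Conditions: CuCl (10 mol %), NH2OH·HCl (0.3 equiv), 30% aq n-BuNH2, Et2O co-solvent, 0 °C, N2; 10 (1.2 equiv) in Et2O added dropwise
Reagents that add atoms: none
Why: In this Cadiot–Chodkiewicz coupling, n-BuNH2 and CuCl convert the terminal alkyne of 7 into a monovalent copper acetylide, which adds oxidatively to the C–Br bond of 10 to give a trivalent copper bis(alkynyl) species, and reductive elimination then forms the C3–C4 sp–sp bond and releases monovalent copper. It is the standard heterocoupling of a 1-bromoalkyne with a terminal alkyne, widely used on free propargylic alcohols and silyl ethers in polyacetylene synthesis. No ring closes and no stereocentre is made, so the carbinol centre of 7 passes through unchanged as the racemate. The selectivity needed is cross-coupling over homocoupling: only 7 can form the acetylide and only 10 carries the halide, NH2OH·HCl reduces any divalent copper that would drive Glaser dimerisation of 7, and slow addition of 10 at 0 °C keeps its concentration low so that halogen–copper exchange and its dimerisation stay minor. Et2O keeps the waxy C20 alkynol in contact with the aqueous amine phase, and 11 (one free OH) should separate easily from the two symmetrical dimers (two free OH groups or none).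

Step 7
Reactants: 11 1-(tert-butyldimethylsilyloxy)-21-methyldocosa-2,4-diyn-6-ol (racemic)
Product: 13 1-[5-(tert-butyldimethylsilyloxymethyl)-1H-pyrrol-2-yl]-16-methylheptadecan-1-ol (racemic), via aminoenyne 12 (not isolated)
Conditions: CuCl (20 mol %), NH3 (condensed, large excess), degassed THF, sealed pressure vessel, 100 °C; filtration through basic Al2O3, crude 13 used at once
Reagents that add atoms: ammonia, N
Why: In this copper-catalysed double hydroamination of a conjugated diyne, NH3 adds to the CuCl-activated diyne at a terminus (drawn at the less hindered C5) to give aminoenyne 12, whose nitrogen closes 5-endo-dig onto C2 of the second copper-bound alkyne and tautomerises to the aromatic pyrrole with no atom lost; the reaction type is established for 1,6-dioxygenated 2,4-diynes with primary amines and for simple diynes with ammonia, and the basic medium protects both acid-labile pyrrolylmethyl C–O bonds while the carbinol centre stays racemic.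

Step 8
Reactants: 13 1-[5-(tert-butyldimethylsilyloxymethyl)-1H-pyrrol-2-yl]-16-methylheptadecan-1-ol (racemic)
Product: 14 1-[5-(tert-butyldimethylsilyloxymethyl)-1H-pyrrol-2-yl]-16-methylheptadecan-1-one
Conditions: activated MnO2 (15 equiv), CH2Cl2, rt
Reagents that add atoms: none
Why: MnO2 oxidises benzylic-type carbinols under neutral conditions, so it should attack only the free pyrrole-conjugated C1' carbinol (C6 is blocked as its silyl ether), give a vinylogous-amide ketone that deactivates the ring towards further oxidation, and remove the only stereocentre.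

Step 9
Reactants: 14 1-[5-(tert-butyldimethylsilyloxymethyl)-1H-pyrrol-2-yl]-16-methylheptadecan-1-one
Product: 15 1-[5-(hydroxymethyl)-1H-pyrrol-2-yl]-16-methylheptadecan-1-one (target)
Conditions: Bu4NF (1.5 equiv), AcOH (1.5 equiv), THF, 0 °C to rt
Reagents that add atoms: none
Why: Fluoride-induced Si–O cleavage is driven by the strong Si–F bond, and the AcOH buffer keeps the acidic N–H of the acylpyrrole protonated so that azafulvene-type loss of the C6 oxygen is not triggered.

**Compound list**
1 | 1-bromo-4-methylpentane | CC(C)CCCBr | starting material
2 | 12-bromododecan-1-ol | OCCCCCCCCCCCCBr | starting material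
3 | 4-methylpentylmagnesium bromide | CC(C)CCC[Mg]Br | intermediate (not isolated)
4 | 16-methylheptadecan-1-ol | CC(C)CCCCCCCCCCCCCCCO | intermediate
5 | 16-methylheptadecanal | CC(C)CCCCCCCCCCCCCCC=O | intermediate
6 | ethynylmagnesium bromide | C#C[Mg]Br | starting material
7 | 18-methylnonadec-1-yn-3-ol (racemic) | C#CC(O)CCCCCCCCCCCCCCC(C)C | intermediate
8 | propargyl alcohol | C#CCO | starting material
9 | tert-butyldimethyl(prop-2-yn-1-yloxy)silane | C#CCO[Si](C)(C)C(C)(C)C | intermediate
10 | (3-bromoprop-2-yn-1-yloxy)(tert-butyl)dimethylsilane | BrC#CCO[Si](C)(C)C(C)(C)C | intermediate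
11 | 1-(tert-butyldimethylsilyloxy)-21-methyldocosa-2,4-diyn-6-ol (racemic) | CC(C)CCCCCCCCCCCCCCC(O)C#CC#CCO[Si](C)(C)C(C)(C)C | intermediate
12 | (Z)-2-amino-1-(tert-butyldimethylsilyloxy)-21-methyldocos-2-en-4-yn-6-ol (racemic) | CC(C)CCCCCCCCCCCCCCC(O)C#C/C=C(N)/CO[Si](C)(C)C(C)(C)C | intermediate (not isolated)
13 | 1-[5-(tert-butyldimethylsilyloxymethyl)-1H-pyrrol-2-yl]-16-methylheptadecan-1-ol (racemic) | CC(C)CCCCCCCCCCCCCCC(O)c1ccc(CO[Si](C)(C)C(C)(C)C)[nH]1 | intermediate
14 | 1-[5-(tert-butyldimethylsilyloxymethyl)-1H-pyrrol-2-yl]-16-methylheptadecan-1-one | CC(C)CCCCCCCCCCCCCCC(=O)c1ccc(CO[Si](C)(C)C(C)(C)C)[nH]1 | intermediate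
15 | 1-[5-(hydroxymethyl)-1H-pyrrol-2-yl]-16-methylheptadecan-1-one | CC(C)CCCCCCCCCCCCCCC(=O)c1ccc(CO)[nH]1 | target

**Step count**
Total step count: 9.
Longest linear sequence: 7 steps (steps 1, 2, 3, 6, 7, 8, 9).

**Steps most likely to fail**

Step 7. Ammonia binds copper strongly and is a modest nucleophile, so the first addition may be slow. Base-induced isomerisation of the propargylic carbinol, thermal polymerisation of the diyne, or ionisation of the pyrrolylmethyl C–O bonds of the product could then outrun ring closure. The fallback sets out from 11 and comes back at 13, and brings nitrogen in as a primary amine with a removable group. Heating 11 with benzylamine (3 equiv) and CuCl (10 mol %) in DMF at 100 °C is the well-established primary-amine form of the diyne-to-pyrrole reaction. It should give 1-[1-benzyl-5-(tert-butyldimethylsilyloxymethyl)-1H-pyrrol-2-yl]-16-methylheptadecan-1-ol F1. Dissolving-metal cleavage of the N-benzyl group (Na, liquid NH3, THF, −78 °C, short contact, quench with solid NH4Cl) should then free N1 and return 13. The electron-rich pyrrole is not reduced under these conditions, and the alkoxide and silyl ether are inert at that temperature.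

Step 8. Oxidation at the hindered secondary carbinol may be slow. Meanwhile the electron-rich ring could ionise at C1' or C6 on the slightly acidic oxide surface and oligomerise, or the ring itself could be oxidised. The fallback sets out from 13 and comes back at 15, and replaces selective oxidation by global oxidation followed by selective reduction. Bu4NF/AcOH in THF should give 1-[5-(hydroxymethyl)-1H-pyrrol-2-yl]-16-methylheptadecan-1-ol F2. Excess activated MnO2 in CH2Cl2 should oxidise the unhindered primary carbinol first; the formyl group so formed deactivates the ring while the secondary carbinol follows, giving 5-(16-methylheptadecanoyl)-1H-pyrrole-2-carbaldehyde F3. One hydride equivalent of NaBH4 in THF/EtOH at −20 °C should reduce the more electrophilic aldehyde in preference to the alkyl pyrrolyl ketone and deliver 15.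

Step 6. Homocoupling may compete: Glaser-type dimerisation of the acetylide after adventitious oxidation of copper, or dimerisation of the bromoalkyne after halogen–copper exchange. Poor mixing of the waxy alkynol with the aqueous amine phase could make this worse. The fallback sets out from 9 and 5 and comes back at 11, and builds the diyne without pairing two alkynes. Sonogashira coupling of 9 with 1,1-dichloroethene (5 equiv, Pd(PPh3)4 5 mol %, CuI 5 mol %, n-BuNH2, toluene, rt) should give tert-butyl[(4-chloropent-4-en-2-yn-1-yl)oxy]dimethylsilane F4. LDA (2.2 equiv, THF, −78 °C) should remove HCl and the acetylenic proton in one operation to give lithium 5-(tert-butyldimethylsilyloxy)penta-1,3-diyn-1-ide F5. Addition of F5 to aldehyde 5 at −78 °C, followed by aqueous work-up, should give 11.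

**Further compounds**
F1 | step 7 | 1-[1-benzyl-5-(tert-butyldimethylsilyloxymethyl)-1H-pyrrol-2-yl]-16-methylheptadecan-1-ol (racemic) | CC(C)CCCCCCCCCCCCCCC(O)c1ccc(CO[Si](C)(C)C(C)(C)C)n1Cc1ccccc1
F2 | step 8 | 1-[5-(hydroxymethyl)-1H-pyrrol-2-yl]-16-methylheptadecan-1-ol (racemic) | CC(C)CCCCCCCCCCCCCCC(O)c1ccc(CO)[nH]1
F3 | step 8 | 5-(16-methylheptadecanoyl)-1H-pyrrole-2-carbaldehyde | CC(C)CCCCCCCCCCCCCCC(=O)c1ccc(C=O)[nH]1
F4 | step 6 | tert-butyl[(4-chloropent-4-en-2-yn-1-yl)oxy]dimethylsilane | C=C(Cl)C#CCO[Si](C)(C)C(C)(C)C
F5 | step 6 | lithium 5-(tert-butyldimethylsilyloxy)penta-1,3-diyn-1-ide | [Li]C#CC#CCO[Si](C)(C)C(C)(C)C
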